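Its constants belong to no real substance; what happens was integrated by code.

The target in this flask is made from nucleophile that has to dissolve first, so you can reckon its mean rate of formation from the feed of dissolving solid.

    buffer acid ⇌ buffer base + acid, settled at all times (K1 = 5.0 × 10⁻⁵ M)
    protonated nucleophile ⇌ nucleophile + acid, settled at all times (K2 = 2.5 × 10⁻⁸ M)
    solid nucleophile ⇌ nucleophile, rate k3*(cs3 - [nucleophile]) while solid is left; crystals form when [nucleophile] > cs3 (cs3 = 11 mM, k3 = 0.020 min⁻¹)
    electrophile + nucleophile → acid + target + leaving group (k4 = 98 M⁻¹ min⁻¹)
    target + leaving group → side product (k5 = 0.60 M⁻¹ min⁻¹)
    nucleophile + protic impurity → quenched reagent (k6 = 3.8 M⁻¹ min⁻¹)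

electrophile 0.019 M; buffer base 9.50 mM; buffer acid 1.90 mM; protic impurity 9.50 mM; solid nucleophile 0.0190 M; time 30 min

- part of the electrophile that has reacted at 30 min
- pH of the solution at 30 min

- acid is the free proton; pH is minus the decimal logarithm of its molar concentration
- solid nucleophile is a solid; its amount is given per volume of the solution
- at the start none of the solid nucleophile is in solution
- run time (flask): 30 min

My reckoning starts from the feed. While [nucleophile] stays far below solubility, the solid feeds 0.220 mM min⁻¹. A free nucleophile has a half-life of 0.37 min against the electrophile, far shorter than the run, so I take dissolution as the rate-limiting step.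

Two things slow target formation below the feed. At the starting pH, free nucleophile is 0.00250 of the protonated form, so I count the first 1.90 mM of feed as taken up by the buffer acid. In my reckoning that is a lag of 8.64 min, which leaves a factor of 0.712 of the run. After the lag, each substitution frees a proton that protonates another nucleophile, so half of the feed makes target, a factor of 0.5.

Together these give the mean making rate, the feed less the buffer acid spread over the run, then halved: 0.0783 mM min⁻¹. Over the run that is 12.4% of the electrophile.

Replacing the curve by this mean needs a check. A steady rate of half the feed needs [nucleophile] of 0.0591 mM, which is far below solubility, and the 6.60 mM that the feed brings over the run is less than the solid charged. I reckon no pH.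

The forecast gives 12.9%, within 11.8% to 14%, and pH 5.85, on the ground that “each substitution releases a proton that protonates another nucleophile”. Its figure is higher than mine.

The simulation gives 12.8% and pH 5.83, a mean of 0.0813 mM min⁻¹ against my 0.0783 mM min⁻¹. At 15.0 min, the nucleophile's half-life by target formation was 0.39 min, far shorter than the electrophile's 110 min by the same step, with [nucleophile] at 6.25 × 10⁻⁵ M and 96.0% of the electrophile still there. With the time and the other amounts held, the reacted part has moved by 5 points at 0.0132 M or 0.0330 M of electrophile.

In the neighbour flask with 0.032 M of electrophile, the same 0.0783 mM min⁻¹ gives 7.34%. The simulation of that flask gives 8.05%.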